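**Assumption:** Kuwanon T has no stereocentres and no E/Z-defined alkenes (both prenyl groups end in CMe2), so it is achiral and there is no enantiomer to control.

## Retrosynthetic overview
1. Target ⇐ global MOM removal ⇐ C3-prenylation (C3 lithiation) of the tetra-MOM 3'-prenylflavone 11.
2. Key disconnection C4–C4a: flavone 11 ⇐ o-hydroxyaryl ynone 10 ⇐ photo-Fries rearrangement of aryl arylpropiolate 9 (ArO–C(O) homolysis, phenoxyl/alkynoyl radical pair, ortho recombination).
3. Ester 9 ⇐ phenol 3 + arylpropiolic acid 8 (aryl iodide 6 + propiolic acid).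
4. Both arenes ⇐ one intermediate, 1,3-bis(MOM-oxy)benzene 2 from resorcinol: A ring by Ir meta-C–H borylation/oxidation, B ring by two directed ortho-lithiations (prenyl, then iodine).
5. Ring order: rings A and B are carried in from resorcinol; only the pyranone C ring is built, last, in the step-7 cascade.

## Route

**Step 1**
Reactants: 1, resorcinol
Product: 2, 1,3-bis(methoxymethoxy)benzene
Conditions: NaH, MOMCl, DMF, 0 °C → rt
Reagents that add atoms: chloromethyl methyl ether, COCCl
Why: Williamson-type O-alkylation of both phenols; MOM serves later as the ortho-lithiation director and as a base-stable protecting group.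

**Step 2**
Reactants: 2, 1,3-bis(methoxymethoxy)benzene
Product: 3, 3,5-bis(methoxymethoxy)phenol
Conditions: [Ir(OMe)(cod)]2 (1.5 mol %), dtbpy (3 mol %), B2pin2, THF, 80 °C; then 30% H2O2, aq NaOH, 0 °C (one pot)
Reagents that add atoms: hydrogen peroxide, OO (supplies the phenol O; boron from B2pin2 is not retained)
Why: Sterically controlled Ir-catalysed C–H borylation goes to C5, the only C–H with no ortho substituent, and basic peroxide oxidation of the aryl-Bpin gives the phenol without touching the MOM ethers.

**Step 3**
Reactants: 2, 1,3-bis(methoxymethoxy)benzene; 4, prenyl bromide (1-bromo-3-methylbut-2-ene)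
Product: 5, 1,3-bis(methoxymethoxy)-2-(3-methylbut-2-en-1-yl)benzene
Conditions: n-BuLi, THF, 0 °C → rt; then 4, −78 °C → rt
Reagents that add atoms: none
Why: Directed ortho-metalation occurs at C2 between the two MOM ethers, and the aryllithium is alkylated at the primary carbon of prenyl bromide (SN2).

**Step 4**
Reactants: 5
Product: 6, 1-iodo-2,4-bis(methoxymethoxy)-3-(3-methylbut-2-en-1-yl)benzene
Conditions: n-BuLi, TMEDA, THF, −20 → 0 °C; then I2 (1.05 equiv), −78 °C
Reagents that add atoms: iodine, II
Why: Second directed ortho-metalation at C4 (C4 and C6 are equivalent), then fast iodinolysis at −78 °C, where I2 does not add to the trisubstituted alkene.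

**Step 5**
Reactants: 6; 7, propiolic acid
Product: 8, 3-[2,4-bis(methoxymethoxy)-3-(3-methylbut-2-en-1-yl)phenyl]prop-2-ynoic acid
Conditions: Pd(PPh3)2Cl2 (5 mol %), dppb (10 mol %), DBU, DMSO, 35 °C
Reagents that add atoms: none
Why: Copper-free Sonogashira coupling of an aryl iodide with propiolic acid; near room temperature the carboxyl group is kept (decarboxylative coupling needs about 80 °C or more).

**Step 6**
Reactants: 8; 3, 3,5-bis(methoxymethoxy)phenol
Product: 9, 3,5-bis(methoxymethoxy)phenyl 3-[2,4-bis(methoxymethoxy)-3-(3-methylbut-2-en-1-yl)phenyl]prop-2-ynoate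
Conditions: DCC, DMAP (5 mol %), CH2Cl2, 0 °C → rt
Reagents that add atoms: none
Why: Steglich esterification, the standard way to make aryl 3-arylpropiolates, under neutral conditions that MOM and prenyl tolerate.

**Step 7 (key step, telescoped)**
Reactants: 9
Product: 11, 5,7-bis(methoxymethoxy)-2-[2,4-bis(methoxymethoxy)-3-(3-methylbut-2-en-1-yl)phenyl]-4H-chromen-4-one, via non-isolated 10, 1-[2-hydroxy-4,6-bis(methoxymethoxy)phenyl]-3-[2,4-bis(methoxymethoxy)-3-(3-methylbut-2-en-1-yl)phenyl]prop-2-yn-1-one
Conditions: hν (254 nm, quartz), degassed MeCN (about 5 mM), rt; concentrate; K2CO3, acetone, reflux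
Reagents that add atoms: none
Why: Photo-Fries rearrangement: excitation homolyses the ArO–C(O) bond, and the caged phenoxyl/alkynoyl radical pair recombines at an ortho carbon (the two are equivalent) to form C4–C4a. The resulting H-bonded ynone 10 is photostable, and carbonate in aprotic acetone closes it by 6-endo-dig oxa-Michael addition to the flavone. The para-acyl by-product cannot cyclise and is separated, and escaped phenol 3 is recovered.

**Step 8**
Reactants: 11; 4, prenyl bromide
Product: 12, 5,7-bis(methoxymethoxy)-2-[2,4-bis(methoxymethoxy)-3-(3-methylbut-2-en-1-yl)phenyl]-3-(3-methylbut-2-en-1-yl)-4H-chromen-4-one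
Conditions: LDA (1.2 equiv), THF, −78 °C, 20 min; then 4, DMPU, −78 → −40 °C
Reagents that add atoms: none
Why: Flavones are deprotonated selectively at C3 by LDA at −78 °C (the vinyllithium is chelated by the 2'-OMOM oxygen), and SN2 alkylation with prenyl bromide gives the linear prenyl group; LDA does not ortho-lithiate the MOM-flanked aryl C–H positions at this temperature.

**Step 9**
Reactants: 12
Product: 13, Kuwanon T
Conditions: 3 M aq HCl, MeOH–THF, 40 °C, stopped at full conversion
Reagents that add atoms: none
Why: Acetal hydrolysis removes all four MOM groups under mild acid; short time and low temperature keep the free phenols from adding to the prenyl groups.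

## Compound list
1 | resorcinol | Oc1cccc(O)c1 | starting material
2 | 1,3-bis(methoxymethoxy)benzene | COCOc1cccc(OCOC)c1 | intermediate
3 | 3,5-bis(methoxymethoxy)phenol | COCOc1cc(O)cc(OCOC)c1 | intermediate
4 | prenyl bromide (1-bromo-3-methylbut-2-ene) | CC(C)=CCBr | starting material
5 | 1,3-bis(methoxymethoxy)-2-(3-methylbut-2-en-1-yl)benzene | COCOc1cccc(OCOC)c1CC=C(C)C | intermediate
6 | 1-iodo-2,4-bis(methoxymethoxy)-3-(3-methylbut-2-en-1-yl)benzene | COCOc1ccc(I)c(OCOC)c1CC=C(C)C | intermediate
7 | propiolic acid | C#CC(=O)O | starting material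
8 | 3-[2,4-bis(methoxymethoxy)-3-(3-methylbut-2-en-1-yl)phenyl]prop-2-ynoic acid | COCOc1ccc(C#CC(=O)O)c(OCOC)c1CC=C(C)C | intermediate
9 | 3,5-bis(methoxymethoxy)phenyl 3-[2,4-bis(methoxymethoxy)-3-(3-methylbut-2-en-1-yl)phenyl]prop-2-ynoate | COCOc1cc(OCOC)cc(OC(=O)C#Cc2ccc(OCOC)c(CC=C(C)C)c2OCOC)c1 | intermediate
10 | 1-[2-hydroxy-4,6-bis(methoxymethoxy)phenyl]-3-[2,4-bis(methoxymethoxy)-3-(3-methylbut-2-en-1-yl)phenyl]prop-2-yn-1-one | COCOc1cc(O)c(C(=O)C#Cc2ccc(OCOC)c(CC=C(C)C)c2OCOC)c(OCOC)c1 | intermediate (not isolated)
11 | 5,7-bis(methoxymethoxy)-2-[2,4-bis(methoxymethoxy)-3-(3-methylbut-2-en-1-yl)phenyl]-4H-chromen-4-one | COCOc1cc(OCOC)c2c(c1)oc(-c1ccc(OCOC)c(CC=C(C)C)c1OCOC)cc2=O | intermediate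
12 | 5,7-bis(methoxymethoxy)-2-[2,4-bis(methoxymethoxy)-3-(3-methylbut-2-en-1-yl)phenyl]-3-(3-methylbut-2-en-1-yl)-4H-chromen-4-one | COCOc1cc(OCOC)c2c(c1)oc(-c1ccc(OCOC)c(CC=C(C)C)c1OCOC)c(CC=C(C)C)c2=O | intermediate
13 | Kuwanon T | CC(C)=CCc1c(O)ccc(-c2oc3cc(O)cc(O)c3c(=O)c2CC=C(C)C)c1O | target

## Summary
Total steps: 9 (step 7 is two operations without intermediate purification).
Longest linear sequence: 8 steps (1 → 2 → 5 → 6 → 8 → 9 → 11 → 12 → 13, i.e. steps 1, 3, 4, 5, 6, 7, 8, 9).

Three steps most likely to fail:
- **Step 7 (photo-Fries/cyclisation).** Risks are a modest ortho yield, para-acyl migration, cage escape back to phenol 3, photoreaction of the allyl-arene unit, and some 5-exo aurone. Fallback: form C4–C4a by acyl-radical aromatic substitution instead. Couple 6 with propargyl alcohol and oxidise to the ynal, add phenol 3 by oxa-Michael to give the β-aryloxy enal, then generate the acyl radical from the aldehyde (TBHP, Bu4NBr) to cyclise onto the A ring, as in xanthone syntheses from 2-aryloxybenzaldehydes.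
- **Step 8 (C3 lithiation/prenylation).** Risks are ring-opening of the 3-lithioflavone to the ynone phenoxide (then O-prenylation) and sluggish alkylation. Fallback: trap the C3 anion with I2 to give the 3-iodoflavone, then install prenyl by radical addition–fragmentation with 3-methyl-3-(phenylsulfonyl)but-1-ene under (Bu3Sn)2/hν (the vinyl radical adds to the CH2= terminus and PhSO2• is expelled).
- **Step 9 (acidic MOM removal).** Risk is acid-catalysed chroman formation from 2'-OH or 4'-OH adding to the 3'-prenyl group. Fallback: change the protecting group from step 1 to SEM (SEMCl; same lithiation and borylation chemistry) and finish with fluoride (TBAF, DMPU, 60 °C), so no acid is used after the prenyl groups are in place.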